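**Retrosynthetic overview**

1. Feature: in ring A (the quinone; C1 = carbonyl between the two methoxy carbons, C3 = carbon carrying the side chain) the oxygens on C2 (OMe), C4 (C=O) and C6 (OMe) are mutually meta, with the chain on C3. This is the pattern of a folded triketide; only the C1 oxygen is not acetate-derived.
2. Evelynin 13 ⇐ ketal hydrolysis and O-methylation (C6–OMe) ⇐ hydroxyquinone 11 ⇐ Teuber oxidation of resorcinol 10, which adds the C1 oxygen.
3. Ring A of 10 ⇐ 4-methoxy-6-methyl-2-pyrone 8, by methoxide ring opening and Claisen closure forming C4–C5 (pyrone C2 to the carbon of the pyrone 6-methyl group).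
4. Pyrone 8 ⇐ C3 Michael addition of triacetic acid lactone 4 to the aryl vinyl ketone made from veratrole 1 and 3-chloropropanoyl chloride 2, then O-methylation and ketalization.
5. Ring order: the veratrole ring and the pyrone are bought; ring A is the only ring built (step 5), by transformation of the pyrone.

Key step: step 5

Remark: the ring-opened intermediate 9 is the (2E) enoate by the CIP rules; this is the geometry in which the ester carbon and the CH2C(O)CH3 arm are cis on the double bond, as in the pyrone.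

**Route**

Step 1
Reactants: 1 veratrole; 2 3-chloropropanoyl chloride
Product: 3 3-chloro-1-(3,4-dimethoxyphenyl)propan-1-one
Conditions: AlCl3 (1.2 equiv), CH2Cl2, 0 °C to rt; ice/aq. HCl
Reagents that add atoms: none
Why: Friedel–Crafts acylation, in which the acylium ion attacks para to one methoxy group of veratrole and the ketone formed deactivates the ring against a second acylation.

Step 2
Reactants: 3 3-chloro-1-(3,4-dimethoxyphenyl)propan-1-one; 4 triacetic acid lactone (1.3 equiv)
Product: 6 3-[3-(3,4-dimethoxyphenyl)-3-oxopropyl]-4-hydroxy-6-methyl-2H-pyran-2-one, via aryl vinyl ketone 5 (not isolated)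
Conditions: Et3N (2.2 equiv), MeCN, 60 °C; then aq. HCl to pH 3, 0 °C
Reagents that add atoms: none
Why: Et3N eliminates HCl from the β-chloro ketone to the enone, and the triethylammonium enolate of the 4-hydroxy-2-pyrone adds through its nucleophilic C3 in a Michael addition of the kind used for warfarin-type adducts, O-addition being reversible.

Step 3
Reactants: 6 3-[3-(3,4-dimethoxyphenyl)-3-oxopropyl]-4-hydroxy-6-methyl-2H-pyran-2-one
Product: 7 3-[3-(3,4-dimethoxyphenyl)-3-oxopropyl]-4-methoxy-6-methyl-2H-pyran-2-one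
Conditions: Me2SO4 (1.2 equiv), K2CO3 (2 equiv), acetone, reflux
Reagents that add atoms: dimethyl sulfate, COS(=O)(=O)OC
Why: O-methylation of the vinylogous acid through its carbonate-generated anion, conditions that convert 4-hydroxy-2-pyrones into 4-methoxy-2-pyrones and under which any cyclic hemiketal form of 6 reacts through the open enolate.

Step 4
Reactants: 7 3-[3-(3,4-dimethoxyphenyl)-3-oxopropyl]-4-methoxy-6-methyl-2H-pyran-2-one
Product: 8 3-{2-[2-(3,4-dimethoxyphenyl)-1,3-dioxolan-2-yl]ethyl}-4-methoxy-6-methyl-2H-pyran-2-one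
Conditions: Me3SiOCH2CH2OSiMe3 (2 equiv), TMSOTf (10 mol%), CH2Cl2, −20 °C to rt; pyridine quench
Reagents that add atoms: 1,2-bis(trimethylsilyloxy)ethane, C[Si](C)(C)OCCO[Si](C)(C)C
Why: Noyori ketalization, in which the silylated oxocarbenium ion of the aryl ketone (stabilized by the p-methoxyaryl group) is captured by the bis-silyl glycol under aprotic conditions that leave the methoxypyrone untouched, driven by formation of (Me3Si)2O.

Step 5
Reactants: 8 3-{2-[2-(3,4-dimethoxyphenyl)-1,3-dioxolan-2-yl]ethyl}-4-methoxy-6-methyl-2H-pyran-2-one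
Product: 10 4-{2-[2-(3,4-dimethoxyphenyl)-1,3-dioxolan-2-yl]ethyl}-5-methoxybenzene-1,3-diol, via ring-opened keto ester 9 (not isolated)
Conditions: Mg(OMe)2 (5 equiv), degassed MeOH, reflux, Ar; then cold 0.5 M aq. HCl to pH 5–6
Reagents that add atoms: none
Why: Methoxide adds to the lactone carbonyl C2 and the ring opens to the magnesium-chelated keto ester 9, in which the ester carbon and the CH2C(O)CH3 arm stay cis on the enol ether double bond inherited from the pyrone. The enolate of the terminal methyl ketone then attacks the ester carbonyl, forming the bond between the former pyrone 6-methyl carbon and C2 (C4–C5 of ring A); methoxide leaves and enolization to the arene, held as its magnesium phenoxide, makes the sequence irreversible. The closest known reaction is the Mg(OMe)2-induced recyclization of triacetic acid lactone methyl ether to phloroglucinol monomethyl ether, a biomimetic Claisen (Dieckmann-type) condensation. Ring A closes in the 6-(enolendo)-exo-trig mode, and no stereocentre is formed. The step needs chemoselectivity for this Claisen closure over aldol closures; the dioxolane secures it by leaving the methyl ketone as the only enolizable carbonyl, and the doubly activated CH2 could only close a four-membered ring. Relactonization is the one other pathway open to 9 and merely returns 8.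

Step 6
Reactants: 10 4-{2-[2-(3,4-dimethoxyphenyl)-1,3-dioxolan-2-yl]ethyl}-5-methoxybenzene-1,3-diol
Product: 11 5-{2-[2-(3,4-dimethoxyphenyl)-1,3-dioxolan-2-yl]ethyl}-2-hydroxy-6-methoxycyclohexa-2,5-diene-1,4-dione
Conditions: ON(SO3K)2 (2.5 equiv), aq. KH2PO4/Na2HPO4 (pH 7)–acetone, 0 °C to rt; then citric acid to pH 4 at 0 °C, EtOAc
Reagents that add atoms: dipotassium nitrosodisulfonate (Fremy's salt), [K+].[K+].[O]N(S(=O)(=O)[O-])S(=O)(=O)[O-]
Why: Teuber oxidation, in which one nitroxyl radical abstracts the phenolic hydrogen and a second couples at the only unsubstituted para position (the CH between the methoxy and hydroxy carbons, para to the hydroxyl next to the chain), so that loss of HN(SO3K)2 should give the p-quinone with the other hydroxyl retained as a vinylogous acid.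

Step 7
Reactants: 11 5-{2-[2-(3,4-dimethoxyphenyl)-1,3-dioxolan-2-yl]ethyl}-2-hydroxy-6-methoxycyclohexa-2,5-diene-1,4-dione
Product: 12 3-{2-[2-(3,4-dimethoxyphenyl)-1,3-dioxolan-2-yl]ethyl}-2,6-dimethoxycyclohexa-2,5-diene-1,4-dione
Conditions: Me2SO4 (1.5 equiv), K2CO3 (2 equiv), acetone, rt to 40 °C
Reagents that add atoms: dimethyl sulfate, COS(=O)(=O)OC
Why: O-methylation of the hydroxyquinone, a vinylogous carboxylic acid, through its anion with the hard electrophile Me2SO4, which should give the more stable p-quinone methyl ether.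

Step 8
Reactants: 12 3-{2-[2-(3,4-dimethoxyphenyl)-1,3-dioxolan-2-yl]ethyl}-2,6-dimethoxycyclohexa-2,5-diene-1,4-dione
Product: 13 evelynin, 3-[3-(3,4-dimethoxyphenyl)-3-oxopropyl]-2,6-dimethoxycyclohexa-2,5-diene-1,4-dione
Conditions: 1 M aq. HCl, THF, rt
Reagents that add atoms: water, O
Why: Acid-catalysed ketal hydrolysis, fast at room temperature because the oxocarbenium ion is stabilized by the 3,4-dimethoxyphenyl group, under conditions the methoxyquinone vinylogous esters should tolerate.

**Compound list**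

1 | veratrole (1,2-dimethoxybenzene) | COc1ccccc1OC | starting material
2 | 3-chloropropanoyl chloride | ClCCC(Cl)=O | starting material
3 | 3-chloro-1-(3,4-dimethoxyphenyl)propan-1-one | COc1ccc(cc1OC)C(=O)CCCl | intermediate
4 | triacetic acid lactone (4-hydroxy-6-methyl-2H-pyran-2-one) | CC1=CC(O)=CC(=O)O1 | starting material
5 | 1-(3,4-dimethoxyphenyl)prop-2-en-1-one | COc1ccc(cc1OC)C(=O)C=C | intermediate
6 | 3-[3-(3,4-dimethoxyphenyl)-3-oxopropyl]-4-hydroxy-6-methyl-2H-pyran-2-one | CC1=CC(O)=C(CCC(=O)c2ccc(OC)c(OC)c2)C(=O)O1 | intermediate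
7 | 3-[3-(3,4-dimethoxyphenyl)-3-oxopropyl]-4-methoxy-6-methyl-2H-pyran-2-one | COC1=C(CCC(=O)c2ccc(OC)c(OC)c2)C(=O)OC(C)=C1 | intermediate
8 | 3-{2-[2-(3,4-dimethoxyphenyl)-1,3-dioxolan-2-yl]ethyl}-4-methoxy-6-methyl-2H-pyran-2-one | COC1=C(CCC2(OCCO2)c3ccc(OC)c(OC)c3)C(=O)OC(C)=C1 | intermediate
9 | methyl (2E)-2-{2-[2-(3,4-dimethoxyphenyl)-1,3-dioxolan-2-yl]ethyl}-3-methoxy-5-oxohex-2-enoate | COC(=O)/C(CCC1(OCCO1)c2ccc(OC)c(OC)c2)=C(/OC)CC(C)=O | intermediate
10 | 4-{2-[2-(3,4-dimethoxyphenyl)-1,3-dioxolan-2-yl]ethyl}-5-methoxybenzene-1,3-diol | COc1cc(O)cc(O)c1CCC2(OCCO2)c3ccc(OC)c(OC)c3 | intermediate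
11 | 5-{2-[2-(3,4-dimethoxyphenyl)-1,3-dioxolan-2-yl]ethyl}-2-hydroxy-6-methoxycyclohexa-2,5-diene-1,4-dione | COC1=C(CCC2(OCCO2)c3ccc(OC)c(OC)c3)C(=O)C=C(O)C1=O | intermediate
12 | 3-{2-[2-(3,4-dimethoxyphenyl)-1,3-dioxolan-2-yl]ethyl}-2,6-dimethoxycyclohexa-2,5-diene-1,4-dione | COC1=CC(=O)C(CCC2(OCCO2)c3ccc(OC)c(OC)c3)=C(OC)C1=O | intermediate
13 | evelynin, 3-[3-(3,4-dimethoxyphenyl)-3-oxopropyl]-2,6-dimethoxycyclohexa-2,5-diene-1,4-dione | COC1=CC(=O)C(CCC(=O)c2ccc(OC)c(OC)c2)=C(OC)C1=O | target

**Step count**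

Total steps: 8. Longest linear sequence: 8 steps (veratrole 1 to evelynin 13; triacetic acid lactone 4 enters at step 2).

**Steps most likely to fail**

1. Step 5. The ester in 9 is α-branched and sits on a tetrasubstituted double bond, so the Claisen closure may be slow. Relactonization to 8, retro-Claisen loss of the acetyl terminus by methoxide, or air oxidation of the electron-rich phenoxide could then take over. Fallback (sets out from 3, comes back at 13): the arene is taken ready-made and its symmetry is used. Enone 5 is liberated from 3 with Et3N in CH2Cl2 and isolated. Bought 1,3,5-trimethoxybenzene F1 is added to it in a Friedel–Crafts conjugate addition (Bi(OTf)3 cat., MeCN, rt) to give 1-(3,4-dimethoxyphenyl)-3-(2,4,6-trimethoxyphenyl)propan-1-one F2. The two free positions of its trimethoxyphenyl ring are equivalent, so Vilsmeier formylation (POCl3, DMF, 0 °C to rt) should give the single aldehyde 3-[3-(3,4-dimethoxyphenyl)-3-oxopropyl]-2,4,6-trimethoxybenzaldehyde F3. Baeyer–Villiger (Dakin-type) oxidation with mCPBA in CH2Cl2 at 0 °C gives 3-[3-(3,4-dimethoxyphenyl)-3-oxopropyl]-2,4,6-trimethoxyphenyl formate F4, which K2CO3 in MeOH cleaves to 3-[3-(3,4-dimethoxyphenyl)-3-oxopropyl]-2,4,6-trimethoxyphenol F5. Oxidative demethylation of this p-methoxyphenol with (NH4)2Ce(NO3)6 in MeCN/H2O at 0 °C should give 13 directly.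

2. Step 6. The nitroxyl radical may couple at the carbon between the two hydroxyls and lead to ortho-quinone products. The hydroxyquinone may also be overoxidized or dimerize, and the ketal may be lost on acidification. Fallback (sets out from 10, comes back at 12): both hydroxyls of 10 are methylated (Me2SO4, K2CO3, acetone) to 2-(3,4-dimethoxyphenyl)-2-[2-(2,4,6-trimethoxyphenyl)ethyl]-1,3-dioxolane F6, whose two ring A C–H positions are equivalent. NBS in MeCN at 0 °C should brominate this more electron-rich ring to 2-[2-(3-bromo-2,4,6-trimethoxyphenyl)ethyl]-2-(3,4-dimethoxyphenyl)-1,3-dioxolane F7. Palladium-catalysed hydroxylation (Pd2(dba)3, tBuXPhos, KOH, dioxane/H2O, 100 °C) gives 3-{2-[2-(3,4-dimethoxyphenyl)-1,3-dioxolan-2-yl]ethyl}-2,4,6-trimethoxyphenol F8. PhI(OAc)2 in MeCN/H2O at 0 °C then oxidizes the p-methoxyphenol to quinone 12 with loss of methanol, and step 8 follows.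

3. Step 4. Ketalization of the conjugated, electron-rich aryl ketone may stay incomplete. The pyrone methoxy oxygen may also add to the oxocarbenium ion, giving a fused pyranopyranone with loss of the methyl group. Fallback (sets out from 3, comes back at 8): the ketal is installed before any pyrone is present and the C3–chain bond is made by cross-coupling. Ketone 3 is ketalized (ethylene glycol, TsOH, toluene, Dean–Stark) to 2-(2-chloroethyl)-2-(3,4-dimethoxyphenyl)-1,3-dioxolane F9. KOtBu in THF eliminates HCl to give 2-(3,4-dimethoxyphenyl)-2-ethenyl-1,3-dioxolane F10. Hydroboration with 9-BBN in THF gives the terminal borane 9-{2-[2-(3,4-dimethoxyphenyl)-1,3-dioxolan-2-yl]ethyl}-9-borabicyclo[3.3.1]nonane F11. Bought 4-methoxy-6-methyl-2H-pyran-2-one F12 is brominated at C3 with NBS in MeCN to 3-bromo-4-methoxy-6-methyl-2H-pyran-2-one F13. B-alkyl Suzuki–Miyaura coupling of F11 with F13 (PdCl2(dppf), K3PO4, THF/H2O, 60 °C) should give 8; this also bypasses steps 2 and 3.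

**Further compounds**

F1 | step 5 | 1,3,5-trimethoxybenzene | COc1cc(OC)cc(OC)c1
F2 | step 5 | 1-(3,4-dimethoxyphenyl)-3-(2,4,6-trimethoxyphenyl)propan-1-one | COc1cc(OC)c(CCC(=O)c2ccc(OC)c(OC)c2)c(OC)c1
F3 | step 5 | 3-[3-(3,4-dimethoxyphenyl)-3-oxopropyl]-2,4,6-trimethoxybenzaldehyde | COc1cc(OC)c(CCC(=O)c2ccc(OC)c(OC)c2)c(OC)c1C=O
F4 | step 5 | 3-[3-(3,4-dimethoxyphenyl)-3-oxopropyl]-2,4,6-trimethoxyphenyl formate | COc1cc(OC)c(CCC(=O)c2ccc(OC)c(OC)c2)c(OC)c1OC=O
F5 | step 5 | 3-[3-(3,4-dimethoxyphenyl)-3-oxopropyl]-2,4,6-trimethoxyphenol | COc1cc(OC)c(CCC(=O)c2ccc(OC)c(OC)c2)c(OC)c1O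
F6 | step 6 | 2-(3,4-dimethoxyphenyl)-2-[2-(2,4,6-trimethoxyphenyl)ethyl]-1,3-dioxolane | COc1cc(OC)c(CCC2(OCCO2)c3ccc(OC)c(OC)c3)c(OC)c1
F7 | step 6 | 2-[2-(3-bromo-2,4,6-trimethoxyphenyl)ethyl]-2-(3,4-dimethoxyphenyl)-1,3-dioxolane | COc1cc(OC)c(CCC2(OCCO2)c3ccc(OC)c(OC)c3)c(OC)c1Br
F8 | step 6 | 3-{2-[2-(3,4-dimethoxyphenyl)-1,3-dioxolan-2-yl]ethyl}-2,4,6-trimethoxyphenol | COc1cc(OC)c(CCC2(OCCO2)c3ccc(OC)c(OC)c3)c(OC)c1O
F9 | step 4 | 2-(2-chloroethyl)-2-(3,4-dimethoxyphenyl)-1,3-dioxolane | COc1ccc(cc1OC)C1(CCCl)OCCO1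
F10 | step 4 | 2-(3,4-dimethoxyphenyl)-2-ethenyl-1,3-dioxolane | COc1ccc(cc1OC)C1(C=C)OCCO1
F11 | step 4 | 9-{2-[2-(3,4-dimethoxyphenyl)-1,3-dioxolan-2-yl]ethyl}-9-borabicyclo[3.3.1]nonane | COc1ccc(cc1OC)C1(CCB2C3CCCC2CCC3)OCCO1
F12 | step 4 | 4-methoxy-6-methyl-2H-pyran-2-one | COC1=CC(=O)OC(C)=C1
F13 | step 4 | 3-bromo-4-methoxy-6-methyl-2H-pyran-2-one | COC1=C(Br)C(=O)OC(C)=C1
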